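All runs come from a simulation for an exercise, and the scatter is random.

A ratio between two closed runs was my way in: I had to say how much target each of four set-ups gives from one charge.

| setting | blue | green | violet | teal | south | east | north-east | west |
|---|---|---|---|---|---|---|---|---|
| starting material | 20 mM | 20 mM | 20 mM | 20 mM | 20 mM | 20 mM | 20 mM | 20 mM |
| first nucleophile | 2 equiv | 1.3 equiv | 3 equiv | 2 equiv | 2.00 equiv | 2.00 equiv | 2.00 equiv | 2.00 equiv |
| second nucleophile | 5 equiv | 5 equiv | 5 equiv | 7.5 equiv | 5.00 equiv | 5.00 equiv | 5.00 equiv (fed, over 2.40 h) | 5.00 equiv |
| remark | run made earlier | run made earlier | run made earlier | run made earlier | everything together in a closed stirred flask, run for 3.0 h | a tube with plug flow, the mixed feed as stated, residence time 3.0 h | all but second nucleophile at the start; second nucleophile goes in evenly over 2.40 h, the run ends at 3.0 h | one stirred flow tank at steady state, fed with the mixture as stated, mean residence time 3.0 h |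
| time |  |  |  |  | 3.0 h | 3.0 h | 3.0 h |  |

- blue (time / min: target / %): 15.0: 9; 30.0: 13; 50.0: 16; 60.0: 21; 80.0: 24; 90.0: 24; 120: 28
- green (time / h: target / %): 0.200: 2; 0.333: 9; 0.417: 10; 0.667: 10; 1.00: 15; 1.50: 18; 2.50: 26
- violet (time / h: target / %): 0.200: 7; 0.333: 9; 0.417: 10; 0.667: 19; 1.00: 26; 1.50: 33; 2.50: 35
- teal (time / h: target / %): 0.200: 7; 0.667: 14; 1.00: 17; 1.50: 22; 2.50: 29

(each reading ± 2 percentage points)

- the stated concentrations are those of everything mixed, before any reaction; amounts are the same in each set-up
- the analysis behind the earlier runs scatters by 2 percentage points, standard deviation
- the feed brings no volume worth counting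
- the earlier runs were made in a closed, stirred flask

- the set-up with the highest amount of target at the outlet or at the end, in percent of the starting material put in ("none" if the first two lie within 2 percentage points) (south / east / north-east / west / none)
- amount of target at the outlet or at the end, in percent of the starting material put in, south
- amount of target at the outlet or at the end, in percent of the starting material put in, east
- amount of target at the outlet or at the end, in percent of the starting material put in, north-east
- amount of target at the outlet or at the end, in percent of the starting material put in, west

Summed over their common times, violet held 1.54 times the target of green, though its charge of first nucleophile was 2.31 times as large. Target rose less than in proportion, so I read it as a share won in a competition. Reading that share as [first nucleophile]/([first nucleophile] + K) gave K = 42.8 mM. For this charge I got 0.935 for my capture number, a selectivity factor, N = [first nucleophile]/K, so I took the share of reacted starting material becoming target to be 0.483.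

One number was not enough. Teal and blue have the same N, yet at their two common times teal held 0.867 of blue's target, so second nucleophile seemed to compete as well.

Blue's readings at 60.0 min and 120 min gave me a first-order exponent over the run of 3.30. From them I reckoned 30.3 % for south and east, and 24.2 % for west. North-east holds on average 0.600 of the charge of second nucleophile, so teal's cost gave a relative gain of 0.107, and 33.6 %, which put north-east above south and east in my reckoning.

The forecast, higher than my reckoning for south and north-east, gave 32 % for south and east, 40 % for north-east and 25 % for west, naming north-east best: “Dosing keeps the second nucleophile low early”.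

The flasks gave 34.1 % in south and east, 37.2 % in north-east and 25.5 % in west, so north-east was best.

    starting material → intermediate (k = 1.80 × 10⁻⁴ s⁻¹)
    first nucleophile + intermediate → target (k = 0.226 L mol⁻¹ s⁻¹)
    second nucleophile + intermediate → other capture product (k = 0.0320 L mol⁻¹ s⁻¹)
    intermediate → solvolysis product (k = 0.00701 s⁻¹)
    intermediate → side product (k = 0.00228 s⁻¹)

At 3.00 h north-east still held 14.3 % of its starting material, with first nucleophile at 81.4 % of charge. N had thus become 0.761. Scaling the share so far, 0.434, by that fall, the remainder should add 5.56 %, for 42.8 % in all; the flask computed at 30.0 h holds 42.5 %.

In a neighbour of north-east charged with 8.0 mM of starting material at the same equivalents, N is 0.374, which scales north-east to 20.9 %; that flask computes to 22.0 %.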